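**Retrosynthetic overview**

- The strategy rests on ring A of the flavone (C4a, C5, C6, C7, C8, C8a): O5 and O8 sit para to each other with the two methoxy carbons C6 and C7 between them. That is a 2,3-dimethoxyhydroquinone, the pattern a thermal ring expansion of a dimethyl squarate adduct delivers.
- Target ⇐ hydrogenolysis of three benzyl ethers ⇐ methylation of O8 alone (O5 is hydrogen-bonded to C4=O) ⇐ 5,8-hydroquinone.
- 5,8-Hydroquinone ⇐ Moore benzannulation (forms C8–C8a, closes ring A) of a 4-hydroxy-4-(4-pyranon-5-yl)-2,3-dimethoxycyclobutenone ⇐ C4a–C5 bond by adding a C5-magnesiated pyranone to dimethyl squarate.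
- Pyranone (ring C, with the B-ring aryl at C2 and OBn at C3) ⇐ 5-iodide (I/Mg exchange fixes the nucleophile at C5) ⇐ 3-hydroxy-4-pyranone ⇐ Achmatowicz product of a 3-bromofuryl carbinol (the bromine supplies the oxidation level of C4) ⇐ 3-bromofuran + 3,4-bis(benzyloxy)benzaldehyde.
- Ring order: B (bought) → C (steps 1–3) → A (step 7).

Key step: step 7

Remark on the chemistry: the target has no stereocentre and no stereogenic axis, so it is one achiral compound. The stereocentres of 4, 5 and 11 are formed racemic and are destroyed later. Pyranone numbering used below: O1, C2 (aryl), C3 (oxygen), C4 (C=O), C5 (CH next to C=O), C6 (CH next to O1).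

**Route**

Step 1
Reactants: 1 3-bromofuran; 2 3,4-bis(benzyloxy)benzaldehyde
Product: 4 rac-[3,4-bis(benzyloxy)phenyl](3-bromofuran-2-yl)methanol, via 3-bromo-2-furyllithium 3 (not isolated)
Conditions: LDA (1.1 equiv), THF, −78 °C, 30 min; then 2, −78 °C; aq NH4Cl
Reagents that add atoms: none
Why: LDA removes the most acidic furan proton at C2 (between the ring oxygen and the bromine) at −78 °C without halogen–metal exchange or halogen dance, and the furyllithium adds to the aldehyde carbonyl (organolithium 1,2-addition) to give a racemic carbinol whose stereocentre is erased in step 3; the bromine is carried because it stores at furan C3 the oxidation level that pyranone C4 needs, a halogen-free Achmatowicz product being two hydrogens richer than a 3-hydroxy-4-pyranone.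

Step 2
Reactants: 4 rac-[3,4-bis(benzyloxy)phenyl](3-bromofuran-2-yl)methanol
Product: 5 2-[3,4-bis(benzyloxy)phenyl]-4-bromo-6-hydroxy-2H-pyran-3(6H)-one (racemic mixture of C2/C6 diastereomers)
Conditions: NBS (1.05 equiv), NaHCO3, THF–H2O (4:1), 0 °C
Reagents that add atoms: water, O
Why: Achmatowicz oxidative ring expansion, in which NBS attacks the free α-position (C5) of the furan much faster than the dialkoxybenzene ring, water opens the furan to the enedione and the carbinol oxygen recloses as the hemiacetal, so that the former furan C3–Br becomes the C4 vinyl bromide; C2 and C6 are formed unselectively and both disappear in step 3.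

Step 3
Reactants: 5 2-[3,4-bis(benzyloxy)phenyl]-4-bromo-6-hydroxy-2H-pyran-3(6H)-one
Product: 6 2-[3,4-bis(benzyloxy)phenyl]-3-hydroxy-4H-pyran-4-one
Conditions: 1 M aq H2SO4–1,4-dioxane (1:2), 80–90 °C
Reagents that add atoms: water, O
Why: This is the second stage of the industrial maltol synthesis (acid hydrolysis of a 4-halo-6-hydroxy-2H-pyran-3(6H)-one), in which enolisation towards C2 and acid-promoted ionisation at C6 make C4 electrophilic, water adds there and HBr is expelled, giving the aromatic 3-hydroxy-4-pyranone with both stereocentres removed; aryl benzyl ethers should survive dilute non-nucleophilic acid at this temperature.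

Step 4
Reactants: 6 2-[3,4-bis(benzyloxy)phenyl]-3-hydroxy-4H-pyran-4-one
Product: 7 3-(benzyloxy)-2-[3,4-bis(benzyloxy)phenyl]-4H-pyran-4-one
Conditions: BnBr (1.2 equiv), K2CO3, DMF, 50 °C
Reagents that add atoms: benzyl bromide, BrCc1ccccc1
Why: Williamson O-alkylation of the acidic enolic 3-hydroxyl (the only OH present) masks it against the Grignard reagent of step 6 as a benzyl ether that leaves in the final hydrogenolysis with the other two.

Step 5
Reactants: 7 3-(benzyloxy)-2-[3,4-bis(benzyloxy)phenyl]-4H-pyran-4-one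
Product: 8 3-(benzyloxy)-2-[3,4-bis(benzyloxy)phenyl]-5-iodo-4H-pyran-4-one
Conditions: I2 (2 equiv), pyridine–CH2Cl2 (1:1), DMAP (0.2 equiv), rt to 40 °C, dark
Reagents that add atoms: iodine, II
Why: Amine-promoted α-iodination of a β-alkoxy enone (Johnson iodination), in which pyridine/DMAP adds reversibly to C6, the enolate is iodinated at C5 (the only CH α to the carbonyl) and the amine is expelled, a pathway closed to the dialkoxyphenyl ring, which I2/pyridine does not attack; the iodide is installed because direct deprotonation of 7 is expected at the oxygen-flanked C6–H and not at C5.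

Step 6
Reactants: 8 3-(benzyloxy)-2-[3,4-bis(benzyloxy)phenyl]-5-iodo-4H-pyran-4-one; 9 dimethyl squarate (3,4-dimethoxycyclobut-3-ene-1,2-dione)
Product: 11 rac-4-{5-(benzyloxy)-6-[3,4-bis(benzyloxy)phenyl]-4-oxo-4H-pyran-3-yl}-4-hydroxy-2,3-dimethoxycyclobut-2-en-1-one (the point of attachment is C5 in the numbering of 7 and 8), via C5-chloromagnesiopyranone 10 (not isolated)
Conditions: iPrMgCl·LiCl (1.1 equiv), THF, −40 °C, 30 min; cannulated into 9 (1.5 equiv), THF, −78 °C; aq NH4Cl at −78 °C
Reagents that add atoms: none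
Why: Iodine–magnesium exchange at −40 °C (faster than addition to the pyranone carbonyl, as established for 3-iodochromones, and cold enough to avoid ring-opening β-elimination) gives the C5 Grignard reagent regiospecifically, which adds 1,2 to one carbonyl of dimethyl squarate (inverse addition onto excess squarate prevents double addition) to give a racemic tertiary carbinol whose stereocentre is consumed in step 7.

Step 7
Reactants: 11 rac-4-{5-(benzyloxy)-6-[3,4-bis(benzyloxy)phenyl]-4-oxo-4H-pyran-3-yl}-4-hydroxy-2,3-dimethoxycyclobut-2-en-1-one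
Product: 14 3-(benzyloxy)-2-[3,4-bis(benzyloxy)phenyl]-5,8-dihydroxy-6,7-dimethoxy-4H-chromen-4-one, via dienylketene 12 (not isolated), via 8aH-chromene-4,8-dione 13 (not isolated)
Conditions: degassed p-xylene (0.02 M), reflux (138 °C), Ar, 1–3 h; work-up under Ar
Reagents that add atoms: none
Why: On heating, the cyclobutenone opens by conrotatory 4π electrocyclic cleavage of the C1–C4 bond to the dienylketene 12, the electron-donating hydroxyl rotating outward so that the pyranonyl group lies on the same side as the ketene. Ring A is then closed by a thermal disrotatory 6π electrocyclisation in which the ketene carbon bonds to pyranone C6, forming C8–C8a and the dienone 13, and enolisation of the C8a hydrogen (α to the new C8 ketone) aromatises it to the 5,8-hydroquinone 14. The reaction type is the Moore rearrangement, known for 4-aryl-, 4-heteroaryl- (furyl, thienyl, pyridyl) and 4-alkenyl-4-hydroxycyclobutenones, with the pyranone C5=C6 bond taking the part of the aryl π bond. No stereocentre survives, since the carbinol carbon of 11 becomes sp2 and the transient C8a centre of 13 is lost on enolisation. The selectivity needed is outward rotation of the hydroxyl (inward rotation would lead to a butenolide by O–H addition to the ketene), and the free 4-OH secures it; site selectivity is not in question because C6 is the only CH carbon next to the point of attachment, the other neighbour being the C4 carbonyl carbon. Oxygen is excluded and the solution kept dilute so that the electron-rich hydroquinone is neither oxidised to the 5,8-quinone nor acylated by ketene.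

Step 8
Reactants: 14 3-(benzyloxy)-2-[3,4-bis(benzyloxy)phenyl]-5,8-dihydroxy-6,7-dimethoxy-4H-chromen-4-one
Product: 15 3-(benzyloxy)-2-[3,4-bis(benzyloxy)phenyl]-5-hydroxy-6,7,8-trimethoxy-4H-chromen-4-one
Conditions: MeI (1.1 equiv), K2CO3 (1.5 equiv), degassed acetone, Ar, rt to 40 °C
Reagents that add atoms: iodomethane, CI
Why: Chelation-controlled mono-O-methylation, in which the 5-OH is locked in a hydrogen bond to the C4 carbonyl and is not alkylated by K2CO3/MeI at this temperature, so only the free 8-OH reacts (the classical partial methylation of 5,8-dihydroxyflavones); air is excluded because the hydroquinone anion autoxidises.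

Step 9
Reactants: 15 3-(benzyloxy)-2-[3,4-bis(benzyloxy)phenyl]-5-hydroxy-6,7,8-trimethoxy-4H-chromen-4-one
Product: 16 3,5,3',4'-tetrahydroxy-6,7,8-trimethoxyflavone
Conditions: H2 (1 atm), 10% Pd/C, THF–MeOH (1:1), rt
Reagents that add atoms: none
Why: Hydrogenolysis of the three benzyl ethers over Pd/C at 1 atm leaves the tetrasubstituted C2=C3 bond of the flavonol, the carbonyl and the methyl ethers untouched and releases the target, which has no stereocentre to set.

**Compound list**

1 | 3-bromofuran | Brc1ccoc1 | starting material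
2 | 3,4-bis(benzyloxy)benzaldehyde | O=Cc1ccc(OCc2ccccc2)c(OCc2ccccc2)c1 | starting material
3 | 3-bromo-2-furyllithium | [Li]c1occc1Br | intermediate
4 | rac-[3,4-bis(benzyloxy)phenyl](3-bromofuran-2-yl)methanol | OC(c1occc1Br)c1ccc(OCc2ccccc2)c(OCc2ccccc2)c1 | intermediate
5 | 2-[3,4-bis(benzyloxy)phenyl]-4-bromo-6-hydroxy-2H-pyran-3(6H)-one (racemic, C2/C6 diastereomer mixture) | O=C1C(Br)=CC(O)OC1c1ccc(OCc2ccccc2)c(OCc2ccccc2)c1 | intermediate
6 | 2-[3,4-bis(benzyloxy)phenyl]-3-hydroxy-4H-pyran-4-one | O=c1ccoc(-c2ccc(OCc3ccccc3)c(OCc3ccccc3)c2)c1O | intermediate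
7 | 3-(benzyloxy)-2-[3,4-bis(benzyloxy)phenyl]-4H-pyran-4-one | O=c1ccoc(-c2ccc(OCc3ccccc3)c(OCc3ccccc3)c2)c1OCc1ccccc1 | intermediate
8 | 3-(benzyloxy)-2-[3,4-bis(benzyloxy)phenyl]-5-iodo-4H-pyran-4-one | O=c1c(I)coc(-c2ccc(OCc3ccccc3)c(OCc3ccccc3)c2)c1OCc1ccccc1 | intermediate
9 | dimethyl squarate | COC1=C(OC)C(=O)C1=O | starting material
10 | {5-(benzyloxy)-6-[3,4-bis(benzyloxy)phenyl]-4-oxo-4H-pyran-3-yl}magnesium chloride (LiCl complex) | O=c1c([Mg]Cl)coc(-c2ccc(OCc3ccccc3)c(OCc3ccccc3)c2)c1OCc1ccccc1 | intermediate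
11 | rac-4-{5-(benzyloxy)-6-[3,4-bis(benzyloxy)phenyl]-4-oxo-4H-pyran-3-yl}-4-hydroxy-2,3-dimethoxycyclobut-2-en-1-one | COC1=C(OC)C(O)(c2coc(-c3ccc(OCc4ccccc4)c(OCc4ccccc4)c3)c(OCc3ccccc3)c2=O)C1=O | intermediate
12 | 4-{5-(benzyloxy)-6-[3,4-bis(benzyloxy)phenyl]-4-oxo-4H-pyran-3-yl}-4-hydroxy-2,3-dimethoxybuta-1,3-dien-1-one (ketene carbon and pyranonyl group cis across the enol C=C, hydroxyl outward) | O=C=C(OC)/C(OC)=C(/O)c1coc(-c2ccc(OCc3ccccc3)c(OCc3ccccc3)c2)c(OCc2ccccc2)c1=O | intermediate
13 | rac-3-(benzyloxy)-2-[3,4-bis(benzyloxy)phenyl]-5-hydroxy-6,7-dimethoxy-4H-chromene-4,8(8aH)-dione | COC1=C(OC)C(O)=C2C(=O)C(OCc3ccccc3)=C(c3ccc(OCc4ccccc4)c(OCc4ccccc4)c3)OC2C1=O | intermediate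
14 | 3-(benzyloxy)-2-[3,4-bis(benzyloxy)phenyl]-5,8-dihydroxy-6,7-dimethoxy-4H-chromen-4-one | COc1c(OC)c(O)c2oc(-c3ccc(OCc4ccccc4)c(OCc4ccccc4)c3)c(OCc3ccccc3)c(=O)c2c1O | intermediate
15 | 3-(benzyloxy)-2-[3,4-bis(benzyloxy)phenyl]-5-hydroxy-6,7,8-trimethoxy-4H-chromen-4-one | COc1c(OC)c(OC)c2oc(-c3ccc(OCc4ccccc4)c(OCc4ccccc4)c3)c(OCc3ccccc3)c(=O)c2c1O | intermediate
16 | 3,5,3',4'-tetrahydroxy-6,7,8-trimethoxyflavone | COc1c(OC)c(O)c2c(=O)c(O)c(-c3ccc(O)c(O)c3)oc2c1OC | target

**Step count and risks**

Total step count: 9. Longest linear sequence: 9 steps (1 or 2 to 16); dimethyl squarate 9 enters as a bought partner in step 6.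

Steps most likely to fail:

1. Step 7. The 6π closure onto the electron-poor C6 terminus of the pyranone may be outrun by other reactions of the ketene: inward rotation of the hydroxyl with lactonisation, intermolecular capture of the ketene by product phenol, or thermal breakdown of the carbinol. Fallback, a classical flavone construction from 2 to 16:
   - Claisen–Schmidt condensation of 2 with the known 1-(2-hydroxy-3,4,5,6-tetramethoxyphenyl)ethanone (KOH, EtOH, rt) would give the chalcone (E)-3-[3,4-bis(benzyloxy)phenyl]-1-(2-hydroxy-3,4,5,6-tetramethoxyphenyl)prop-2-en-1-one F1.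
   - Catalytic I2 in DMSO at 120 °C would cyclise and dehydrogenate it to 2-[3,4-bis(benzyloxy)phenyl]-5,6,7,8-tetramethoxy-4H-chromen-4-one F2.
   - Dimethyldioxirane epoxidation of the C2=C3 bond, then acid-induced opening (cat. TsOH), would give the flavonol 2-[3,4-bis(benzyloxy)phenyl]-3-hydroxy-5,6,7,8-tetramethoxy-4H-chromen-4-one F3.
   - BCl3 (CH2Cl2, −78 to 0 °C) would cleave the carbonyl-chelated 5-O-methyl group and both benzyl ethers, arriving at 16.

2. Step 5. The amine may fail to add to C6 of the aromatic pyranone, leaving no conversion, and more forcing electrophilic conditions would divert iodination to the dialkoxyphenyl ring. Fallback from 7 to 14, bypassing the iodide: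
   - Deprotonation of 7 with LiTMP (THF, −78 °C) at the oxygen-flanked C6–H and addition to 9 would give rac-4-{5-(benzyloxy)-6-[3,4-bis(benzyloxy)phenyl]-4-oxo-4H-pyran-2-yl}-4-hydroxy-2,3-dimethoxycyclobut-2-en-1-one F4.
   - Thermolysis of F4 under the conditions of step 7 would close ring A onto the nucleophilic C5.
   - Because the oxygen pattern of ring A is symmetric, this regioisomeric adduct, and any C5-metalated material formed alongside, converges on 14.

3. Step 3. Hydrolytic replacement of bromide at C4 may be slow relative to ring opening and oligomerisation of the hemiacetal, or the hot acid may start to cleave benzyl ethers. Fallback from 2 to 6, which delivers the C4 oxygen by epoxidation instead of halide hydrolysis: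
   - 2-Furyllithium (furan, n-BuLi, THF, 0 °C) would add to 2 to give rac-[3,4-bis(benzyloxy)phenyl](furan-2-yl)methanol F5.
   - NBS/NaHCO3 in THF–H2O would give 2-[3,4-bis(benzyloxy)phenyl]-6-hydroxy-2H-pyran-3(6H)-one F6.
   - MeOH/CH(OMe)3 with cat. BF3·OEt2 would give the methyl acetal 2-[3,4-bis(benzyloxy)phenyl]-6-methoxy-2H-pyran-3(6H)-one F7.
   - Nucleophilic epoxidation (t-BuOOH, cat. DBU, CH2Cl2, 0 °C) would give 2-[3,4-bis(benzyloxy)phenyl]-4,5-epoxy-6-methoxytetrahydro-2H-pyran-3-one F8.
   - Mild acid (TsOH or Amberlyst-15, wet dioxane, 60 °C) would open the epoxide to the diosphenol, which loses methanol and tautomerises to 6.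

Further compounds
F1 | step 7 | (E)-3-[3,4-bis(benzyloxy)phenyl]-1-(2-hydroxy-3,4,5,6-tetramethoxyphenyl)prop-2-en-1-one | COc1c(OC)c(OC)c(C(=O)/C=C/c2ccc(OCc3ccccc3)c(OCc3ccccc3)c2)c(O)c1OC
F2 | step 7 | 2-[3,4-bis(benzyloxy)phenyl]-5,6,7,8-tetramethoxy-4H-chromen-4-one | COc1c(OC)c(OC)c2c(=O)cc(-c3ccc(OCc4ccccc4)c(OCc4ccccc4)c3)oc2c1OC
F3 | step 7 | 2-[3,4-bis(benzyloxy)phenyl]-3-hydroxy-5,6,7,8-tetramethoxy-4H-chromen-4-one | COc1c(OC)c(OC)c2c(=O)c(O)c(-c3ccc(OCc4ccccc4)c(OCc4ccccc4)c3)oc2c1OC
F4 | step 5 | rac-4-{5-(benzyloxy)-6-[3,4-bis(benzyloxy)phenyl]-4-oxo-4H-pyran-2-yl}-4-hydroxy-2,3-dimethoxycyclobut-2-en-1-one | COC1=C(OC)C(O)(c2cc(=O)c(OCc3ccccc3)c(-c3ccc(OCc4ccccc4)c(OCc4ccccc4)c3)o2)C1=O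
F5 | step 3 | rac-[3,4-bis(benzyloxy)phenyl](furan-2-yl)methanol | OC(c1ccco1)c1ccc(OCc2ccccc2)c(OCc2ccccc2)c1
F6 | step 3 | 2-[3,4-bis(benzyloxy)phenyl]-6-hydroxy-2H-pyran-3(6H)-one (racemic, diastereomer mixture) | O=C1C=CC(O)OC1c1ccc(OCc2ccccc2)c(OCc2ccccc2)c1
F7 | step 3 | 2-[3,4-bis(benzyloxy)phenyl]-6-methoxy-2H-pyran-3(6H)-one (racemic, diastereomer mixture) | O=C1C=CC(OC)OC1c1ccc(OCc2ccccc2)c(OCc2ccccc2)c1
F8 | step 3 | 2-[3,4-bis(benzyloxy)phenyl]-4,5-epoxy-6-methoxytetrahydro-2H-pyran-3-one (racemic, diastereomer mixture) | O=C1C2OC2C(OC)OC1c1ccc(OCc2ccccc2)c(OCc2ccccc2)c1
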